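**Strategy.** Ring A (the cyclohexane) is built by ring contraction, not taken over intact: (S)-carvone is first homologated to a cycloheptenone. Everything rests on a Prins–pinacol cascade that exploits quaternary C-11 (methyl, acetoxy; eunicellane numbering) beside ring-fusion C-10. An oxocarbenium ion, tethered through the C-2 oxygen, adds to C-10 of a 1,2-dimethylcyclohept-2-enyl silyl ether; the 1,2-shift that quenches the C-11 cation closes the cis-fused tetrahydrofuran (ring B), contracts seven to six and expels the carbinol carbon as an acetyl group, which a Baeyer–Villiger oxidation turns into the tertiary acetate. Chelation-controlled Grignard addition (C-3), ring-closing metathesis (ring C) and oxidative lactonisation (ring D) finish the target.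

Key step: step 12

Remark: atoms are given in eunicellane numbering. Ring A = cyclohexane C-1, C-10 to C-14; ring B = tetrahydrofuran C-1, C-2, O, C-9, C-10; ring C = oxonene C-2 to C-9 with O; ring D = ε-lactone C-1, C-2, C-3, O, C-16, C-15, C-14. C-x is the carvone carbonyl carbon that is expelled in step 12; its configuration in 15 to 17 is the expected one and is immaterial.

Step 1
Reactants: 1 methyl (R)-lactate
Product: 2 methyl (R)-2-(tert-butyldimethylsilyloxy)propanoate
Conditions: t-BuMe2SiCl, imidazole, DMF, 0 °C → rt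
Reagents that add atoms: tert-butyldimethylsilyl chloride, CC(C)(C)[Si](C)(C)Cl
Why: Imidazole-promoted O-silylation of a secondary alcohol; the lactate stereocentre is not touched.

Step 2
Reactants: 2 methyl (R)-2-(tert-butyldimethylsilyloxy)propanoate
Product: 3 (R)-2-(tert-butyldimethylsilyloxy)propanal
Conditions: i-Bu2AlH (1.05 equiv), CH2Cl2, −78 °C; aq. KNaC4H4O6 work-up
Reagents that add atoms: none
Why: Partial ester reduction through the tetrahedral aluminate that survives at −78 °C; the α-silyloxy aldehyde should keep its configuration when used at once.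

Step 3
Reactants: 4 triethyl orthoformate
Product: 5 4,4-diethoxy-2-methylbut-1-ene
Conditions: CH2=C(CH3)CH2MgCl (0.5 M in THF), 60 °C
Reagents that add atoms: 2-methylallylmagnesium chloride, CC(=C)C[Mg]Cl
Why: Bodroux–Chichibabin reaction: the allylic Grignard reagent displaces one ethoxide of the orthoester and stops at the acetal.

Step 4
Reactants: 6 (S)-(+)-carvone
Product: 8 kinetic TMS dienol ether of carvone, via lithium dienolate 7 (not isolated)
Conditions: LiN(i-Pr)2, THF, −78 °C; then Me3SiCl, Et3N, −78 → 0 °C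
Reagents that add atoms: chlorotrimethylsilane, C[Si](C)(C)Cl
Why: Kinetic α′-deprotonation of the enone and O-silylation should give the cross-conjugated 2-silyloxydiene; the stereocentre is untouched.

Step 5
Reactants: 8 kinetic TMS dienol ether of carvone
Product: 9 1-silyloxybicyclo[4.1.0]hept-2-ene
Conditions: Et2Zn, CH2I2, toluene, 0 °C → rt
Reagents that add atoms: diiodomethane, ICI
Why: Furukawa–Simmons–Smith cyclopropanation, selective for the electron-rich silyl enol ether double bond and expected anti to the neighbouring isopropenyl group (both new centres are erased in step 6).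

Step 6
Reactants: 9 1-silyloxybicyclo[4.1.0]hept-2-ene
Product: 10 6-chloro-2-methyl-5-(prop-1-en-2-yl)cyclohept-2-en-1-one
Conditions: FeCl3 (2.2 equiv), DMF, 0 °C → rt
Reagents that add atoms: iron trichloride, Cl[Fe](Cl)Cl
Why: Ito–Saegusa oxidative ring expansion: one-electron oxidation, β-scission of the internal cyclopropane bond and chlorine transfer should give the ring-enlarged β-chloro ketone (the C–Cl centre is erased in step 7).

Step 7
Reactants: 10 6-chloro-2-methyl-5-(prop-1-en-2-yl)cyclohept-2-en-1-one
Product: 11 (R)-2-methyl-5-(prop-1-en-2-yl)cyclohept-2-en-1-one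
Conditions: Bu3SnH, AIBN (cat.), PhH, 80 °C
Reagents that add atoms: none
Why: Radical-chain dehalogenation under neutral conditions, which avoids base-induced loss of HCl to the dienone.

Step 8
Reactants: 11 (R)-2-methyl-5-(prop-1-en-2-yl)cyclohept-2-en-1-one
Product: 13 through-conjugated TMS dienol ether, via bromomagnesium dienolate 12 (not isolated)
Conditions: MeMgBr (1.2 equiv), FeCl3 (5 mol %), Et2O, −20 °C; then Me3SiCl, Et3N, DMPU, −20 °C → rt
Reagents that add atoms: chlorotrimethylsilane, C[Si](C)(C)Cl
Why: Iron-catalysed Grignard deprotonation removes the γ-hydrogen and gives the through-conjugated (thermodynamic) dienolate, which is trapped on oxygen as the 1-silyloxy-1,3-diene.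

Step 9
Reactants: 13 through-conjugated TMS dienol ether; 3 (R)-2-(tert-butyldimethylsilyloxy)propanal
Product: 14 γ-aldol adduct (4,5-trans cycloheptenone)
Conditions: BF3·OEt2 (1.1 equiv), CH2Cl2, −78 °C
Reagents that add atoms: none
Why: Vinylogous Mukaiyama aldol reaction: attack at the γ-carbon (the α-carbon is fully substituted) anti to the adjacent isopropenyl group sets C-1, and Felkin–Anh addition to the α-silyloxy aldehyde sets C-2 (2,3-anti).

Step 10
Reactants: 14 γ-aldol adduct
Product: 15 1,2-dimethylcyclohept-2-en-1-ol diol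
Conditions: MeLi (3 equiv), CeCl3 (3 equiv), THF, −78 °C
Reagents that add atoms: methyllithium, [Li]C
Why: 1,2-Addition of the organocerium reagent (no conjugate addition, little enolisation), expected anti to the C-1 side chain; C-x is expelled in step 12.

Step 11
Reactants: 15 1,2-dimethylcyclohept-2-en-1-ol diol
Product: 16 bis(trimethylsilyl) ether
Conditions: Me3SiOTf (2.5 equiv), 2,6-lutidine, CH2Cl2, −78 °C
Reagents that add atoms: trimethylsilyl triflate, C[Si](C)(C)OS(=O)(=O)C(F)(F)F
Why: Silylation of the secondary and the tertiary allylic alcohol with the silyl triflate; no stereocentre changes.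

Step 12
Reactants: 16 bis(trimethylsilyl) ether; 5 4,4-diethoxy-2-methylbut-1-ene
Product: 18 4-acetyl-4-methyl octahydroisobenzofuran, via mixed ethyl acetal 17 (not isolated)
Conditions: Me3SiOTf (0.3 equiv), 2,6-di-tert-butyl-4-methylpyridine (0.3 equiv), CH2Cl2, −78 → −40 °C
Reagents that add atoms: none
Why: Proposed new method: the C-2 silyl ether and acetal 5 exchange under Me3SiOTf to the mixed acetal 17, which ionises to an (E)-oxocarbenium ion; its carbon (C-9) adds to C-10 of the ring alkene and the antiperiplanar ring bond of the neighbouring silyloxy carbinol migrates to C-11 with loss of Me3Si+, so the seven-membered ring contracts to ring A and C-x becomes the acetyl C=O. The closest known reaction type is the Prins–pinacol reaction (pinacol-terminated Prins cyclisation of alkenyl carbinol silyl ethers), here with a carbocycle-contracting instead of a ring-enlarging 1,2-shift. Ring B closes by 5-exo attack of the alkene on the oxocarbenium carbon (endo with respect to C=O+), and ring A arises by the 1,2-shift of the ring CH2 (seven to six). C-10 is fixed by the one-atom tether from C-1 (cis ring fusion), C-9 by the E-oxocarbenium ion with its 2-methylallyl group on the convex face (2,9-cis), and C-11 by anti addition across the alkene (migration on the face opposite to the incoming C-9). The step needs 5-exo over 6-endo closure and ring-bond over methyl migration: the first is secured by the C-11 methyl group (tertiary cation), the second by the pseudo-axial alignment of the ring bond and the strain released on going from seven to six.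

Step 13
Reactants: 18 4-acetyl-4-methyl octahydroisobenzofuran
Product: 19 tertiary acetate
Conditions: Me3SiOOSiMe3, SnCl4, trans-cyclohexane-1,2-diamine, 4 Å MS, CH2Cl2, −20 °C → rt
Reagents that add atoms: bis(trimethylsilyl) peroxide, C[Si](C)(C)OO[Si](C)(C)C
Why: Baeyer–Villiger oxidation with a silyl peroxide that oxidises ketones but not isolated alkenes; the tertiary carbon migrates with retention, so C-11 keeps its configuration.

Step 14
Reactants: 19 tertiary acetate
Product: 20 secondary alcohol
Conditions: Bu4NF, AcOH, THF, 0 °C → rt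
Reagents that add atoms: none
Why: Fluoride desilylation of the secondary TBS ether, buffered with AcOH so that the tertiary acetate survives.

Step 15
Reactants: 20 secondary alcohol
Product: 21 C-2 methyl ketone
Conditions: Dess–Martin periodinane, NaHCO3, CH2Cl2, rt
Reagents that add atoms: none
Why: Dess–Martin oxidation to the α-alkoxy methyl ketone under buffered conditions that should not epimerise C-2.

Step 16
Reactants: 21 C-2 methyl ketone
Product: 22 tertiary alcohol with but-3-enyl chain
Conditions: CH2=CHCH2CH2MgBr (1.3 equiv), MgBr2·OEt2, CH2Cl2/Et2O, −78 °C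
Reagents that add atoms: but-3-enylmagnesium bromide, C=CCC[Mg]Br
Why: Chelation-controlled Grignard addition (Cram chelate between the ring-B oxygen and the ketone) from the C-2–H face sets C-3; the chelated ketone should react far faster than the hindered tertiary acetate at −78 °C.

Step 17
Reactants: 22 tertiary alcohol with but-3-enyl chain
Product: 23 tricyclic oxonene
Conditions: second-generation Grubbs catalyst (H2IMes)(PCy3)Cl2Ru=CHPh (10 mol %), CH2Cl2 (2 mM), 40 °C
Reagents that add atoms: none
Why: Ring-closing metathesis of the but-3-enyl and 2-methylallyl groups (the α-branched isopropenyl group should be inert); the nine-membered ring enforces the Z trisubstituted alkene.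

Step 18
Reactants: 23 tricyclic oxonene
Product: 25 C-16 primary alcohol (diol), via B-alkyl-9-BBN adduct 24 (not isolated)
Conditions: 9-BBN, THF, 0 °C → rt; then H2O2, pH 7 phosphate buffer, 0 °C
Reagents that add atoms: hydrogen peroxide, OO
Why: Hydroboration–oxidation: 9-BBN takes the 1,1-disubstituted alkene before the ring alkene and should attack the C-14–H/C=CH2 eclipsed rotamer anti to C-1, which sets C-15.

Step 19
Reactants: 25 C-16 primary alcohol (diol)
Product: 28 target CNP0332402.2, via hydroxy aldehyde 26 (not isolated), via lactol 27 (not isolated)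
Conditions: TEMPO (20 mol %), PhI(OAc)2 (2.5 equiv), CH2Cl2, rt
Reagents that add atoms: none
Why: TEMPO/PhI(OAc)2 oxidative lactonisation: the primary alcohol is oxidised to the aldehyde, the nearby tertiary hydroxyl closes the seven-membered lactol (7-exo-trig) and this is oxidised to the lactone; no stereocentre is created.

**Compound list**

1 | methyl (R)-lactate | C[C@@H](O)C(=O)OC | starting material
2 | methyl (R)-2-(tert-butyldimethylsilyloxy)propanoate | C[C@@H](O[Si](C)(C)C(C)(C)C)C(=O)OC | intermediate
3 | (R)-2-(tert-butyldimethylsilyloxy)propanal | C[C@@H](O[Si](C)(C)C(C)(C)C)C=O | intermediate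
4 | triethyl orthoformate | CCOC(OCC)OCC | starting material
5 | 4,4-diethoxy-2-methylbut-1-ene | CCOC(OCC)CC(C)=C | intermediate
6 | (S)-(+)-carvone | O=C1C[C@@H](C(C)=C)CC=C1C | starting material
7 | lithium cross-conjugated dienolate of (S)-carvone | [Li+].[O-]C1=C[C@@H](C(C)=C)CC=C1C | intermediate
8 | (S)-trimethyl{[3-methyl-6-(prop-1-en-2-yl)cyclohexa-1,3-dien-2-yl]oxy}silane (kinetic TMS dienol ether of carvone) | C[Si](C)(C)OC1=C[C@@H](C(C)=C)CC=C1C | intermediate
9 | 2-methyl-5-(prop-1-en-2-yl)-1-(trimethylsilyloxy)bicyclo[4.1.0]hept-2-ene, cyclopropane CH2 trans to isopropenyl | C[Si](C)(C)O[C@@]12C[C@@H]1[C@@H](C(C)=C)CC=C2C | intermediate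
10 | 6-chloro-2-methyl-5-(prop-1-en-2-yl)cyclohept-2-en-1-one, chloride trans to isopropenyl | O=C1C[C@H](Cl)[C@@H](C(C)=C)CC=C1C | intermediate
11 | (R)-2-methyl-5-(prop-1-en-2-yl)cyclohept-2-en-1-one | O=C1CC[C@@H](C(C)=C)CC=C1C | intermediate
12 | bromomagnesium through-conjugated dienolate of 11 | [Mg+2].[Br-].[O-]C1=C(C)C=C[C@H](C(C)=C)CC1 | intermediate
13 | trimethyl{[2-methyl-5-(prop-1-en-2-yl)cyclohepta-1,3-dien-1-yl]oxy}silane, C-5 as in 11 | C[Si](C)(C)OC1=C(C)C=C[C@H](C(C)=C)CC1 | intermediate
14 | 4-[(1S,2R)-2-(tert-butyldimethylsilyloxy)-1-hydroxypropyl]-2-methyl-5-(prop-1-en-2-yl)cyclohept-2-en-1-one, 4,5-trans | O=C1CC[C@@H](C(C)=C)[C@@H](C=C1C)[C@H](O)[C@@H](C)O[Si](C)(C)C(C)(C)C | intermediate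
15 | 4-[(1S,2R)-2-(tert-butyldimethylsilyloxy)-1-hydroxypropyl]-1,2-dimethyl-5-(prop-1-en-2-yl)cyclohept-2-en-1-ol, 4,5-trans, 1-OH cis to the C-4 side chain | C[C@@]1(O)CC[C@@H](C(C)=C)[C@@H](C=C1C)[C@H](O)[C@@H](C)O[Si](C)(C)C(C)(C)C | intermediate
16 | bis(trimethylsilyl) ether of 15 | C[C@@]1(O[Si](C)(C)C)CC[C@@H](C(C)=C)[C@@H](C=C1C)[C@H](O[Si](C)(C)C)[C@@H](C)O[Si](C)(C)C(C)(C)C | intermediate
17 | mixed ethyl 3-methylbut-3-enylidene acetal at the C-2 oxygen of 16 (acetal carbon as epimer mixture) | C[C@@]1(O[Si](C)(C)C)CC[C@@H](C(C)=C)[C@@H](C=C1C)[C@H](OC(OCC)CC(C)=C)[C@@H](C)O[Si](C)(C)C(C)(C)C | intermediate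
18 | cis-fused octahydroisobenzofuran: 4-acetyl-4-methyl, 3-(2-methylallyl), 7-(prop-1-en-2-yl), 1-[(R)-1-(tert-butyldimethylsilyloxy)ethyl]; 1,3-cis, acetyl cis to C-3, isopropenyl cis to the C-1 side chain | CC(=O)[C@]1(C)CC[C@@H](C(C)=C)[C@H]2[C@@H]1[C@H](CC(C)=C)O[C@@H]2[C@@H](C)O[Si](C)(C)C(C)(C)C | intermediate
19 | 4-acetoxy analogue of 18 (tertiary acetate, configuration retained) | CC(=O)O[C@]1(C)CC[C@@H](C(C)=C)[C@H]2[C@@H]1[C@H](CC(C)=C)O[C@@H]2[C@@H](C)O[Si](C)(C)C(C)(C)C | intermediate
20 | 1-[(R)-1-hydroxyethyl] analogue of 19 | CC(=O)O[C@]1(C)CC[C@@H](C(C)=C)[C@H]2[C@@H]1[C@H](CC(C)=C)O[C@@H]2[C@@H](C)O | intermediate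
21 | 1-acetyl analogue of 19 (α-alkoxy methyl ketone) | CC(=O)O[C@]1(C)CC[C@@H](C(C)=C)[C@H]2[C@@H]1[C@H](CC(C)=C)O[C@@H]2C(C)=O | intermediate
22 | 1-[(S)-2-hydroxyhex-5-en-2-yl] analogue of 19 | CC(=O)O[C@]1(C)CC[C@@H](C(C)=C)[C@H]2[C@@H]1[C@H](CC(C)=C)O[C@@H]2[C@@](C)(O)CCC=C | intermediate
23 | tricyclic (Z)-oxonene with C-3 hydroxyl, C-11 acetate and C-14 isopropenyl | CC(=O)O[C@]1(C)CC[C@@H](C(C)=C)[C@H]2[C@@H]1[C@@H]1C/C(C)=C\CC[C@](C)(O)[C@H]2O1 | intermediate
24 | B-alkyl-9-borabicyclo[3.3.1]nonane adduct of 23 at C-16 | CC(=O)O[C@]1(C)CC[C@@H]([C@@H](C)CB3C4CCCC3CCC4)[C@H]2[C@@H]1[C@@H]1C/C(C)=C\CC[C@](C)(O)[C@H]2O1 | intermediate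
25 | (15R)-C-16 primary alcohol of 23 (3,16-diol) | CC(=O)O[C@]1(C)CC[C@@H]([C@@H](C)CO)[C@H]2[C@@H]1[C@@H]1C/C(C)=C\CC[C@](C)(O)[C@H]2O1 | intermediate
26 | C-16 aldehyde with free C-3 hydroxyl | CC(=O)O[C@]1(C)CC[C@@H]([C@@H](C)C=O)[C@H]2[C@@H]1[C@@H]1C/C(C)=C\CC[C@](C)(O)[C@H]2O1 | intermediate
27 | seven-membered lactol (C-16 hemiacetal, epimer mixture) | CC(=O)O[C@]1(C)CC[C@@H]2[C@H]3[C@@H]1[C@@H]1C/C(C)=C\CC[C@](C)(OC(O)[C@@H]2C)[C@H]3O1 | intermediate
28 | CNP0332402.2 | CC(=O)O[C@]1(C)CC[C@@H]2[C@H]3[C@@H]1[C@@H]1C/C(C)=C\CC[C@](C)(OC(=O)[C@@H]2C)[C@H]3O1 | target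

**Step count.** 19 steps in total. The longest linear sequence is 16 steps (steps 4 to 19 from (S)-carvone); steps 1 to 3 make the two side-branch building blocks 3 and 5.

**Steps most likely to fail**

1. Step 12 (key step). The oxocarbenium ion may close in the 6-endo sense or be lost to enol-ether formation. The tertiary allylic silyl ether may ionise. The C-11 cation may lose a proton or take up the methyl group instead of the ring bond. The fallback uses known chemistry, sets out from 15 and comes back at 18; it separates bond formation at C-10 from the ring contraction. Hydroxyl-directed epoxidation of 15 (VO(acac)2, t-BuOOH, CH2Cl2) should give the epoxy diol F1, with the oxirane on the face of both hydroxyl groups. PMe3-catalysed oxa-Michael addition of the secondary hydroxyl to but-3-yn-2-one gives the (E)-β-alkoxyvinyl ketone F2. BF3·OEt2 then triggers the semipinacol rearrangement of the 2,3-epoxy alcohol (ring bond anti to the breaking C-11–O bond, seven to six) to the β-hydroxy ketone F3, which has the C-11 configuration of 18. The C-10 hydroxyl is converted (PhOC(S)Cl, pyridine) into the phenyl thionocarbonate F4. Bu3SnH/AIBN generates the C-10 radical, whose 5-exo cyclisation onto the β-alkoxyvinyl ketone closes ring B (cis-fused, 2,9-cis) to the diketone F5. Wittig methylenation (Ph3P=CH2, 1 equiv, THF, 0 °C) of the unhindered acetonyl ketone then gives 18.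

2. Step 13. The hindered ketone may be oxidised too slowly, so that the Lewis acid starts ene or Prins reactions between the activated acetyl group and the nearby 2-methylallyl alkene, or epoxidation competes. The fallback sets out from 18 and comes back at 19; it accepts epoxidation instead of avoiding it. Excess m-CPBA/NaHCO3 carries out the Baeyer–Villiger oxidation and epoxidises both 1,1-disubstituted alkenes to the bis-epoxy acetate F6 (epoxide epimers, immaterial). WCl6/n-BuLi in THF then deoxygenates both epoxides back to the alkenes and gives 19.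

3. Step 19. The lactol may fail to close on the hindered tertiary hydroxyl, so that the oxidation stops at aldehyde 26, which can epimerise at C-15. The fallback sets out from 25 and comes back at 28; it oxidises and cyclises separately. TEMPO/PhI(OAc)2 in MeCN–H2O takes the primary alcohol to the hydroxy acid F7. Yamaguchi lactonisation (2,4,6-trichlorobenzoyl chloride, Et3N, then DMAP, toluene, 80 °C) then closes ring D.

Further compounds
F1 | step 12 | 2,3-epoxide of 15, oxirane cis to both hydroxyl groups | C[C@@]1(O)CC[C@@H](C(C)=C)[C@@H]([C@@H]2O[C@]12C)[C@H](O)[C@@H](C)O[Si](C)(C)C(C)(C)C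
F2 | step 12 | (E)-3-oxobut-1-enyl ether of F1 at the C-2 oxygen | C[C@@]1(O)CC[C@@H](C(C)=C)[C@@H]([C@@H]2O[C@]12C)[C@H](O/C=C/C(C)=O)[C@@H](C)O[Si](C)(C)C(C)(C)C
F3 | step 12 | ring-contracted β-hydroxy ketone (1-acetyl-1-methylcyclohexan-2-ol, hydroxyl cis to the C-1 side chain) | CC(=O)[C@]1(C)CC[C@@H](C(C)=C)[C@@H]([C@@H]1O)[C@H](O/C=C/C(C)=O)[C@@H](C)O[Si](C)(C)C(C)(C)C
F4 | step 12 | O-phenyl thionocarbonate of F3 | CC(=O)[C@]1(C)CC[C@@H](C(C)=C)[C@@H]([C@@H]1OC(=S)Oc1ccccc1)[C@H](O/C=C/C(C)=O)[C@@H](C)O[Si](C)(C)C(C)(C)C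
F5 | step 12 | 3-(2-oxopropyl) analogue of 18 | CC(=O)[C@]1(C)CC[C@@H](C(C)=C)[C@H]2[C@@H]1[C@H](CC(C)=O)O[C@@H]2[C@@H](C)O[Si](C)(C)C(C)(C)C
F6 | step 13 | bis-epoxide of 19 (both 1,1-disubstituted alkenes epoxidised, epimer mixture) | CC(=O)O[C@]1(C)CC[C@@H](C2(C)CO2)[C@H]2[C@@H]1[C@H](CC1(C)CO1)O[C@@H]2[C@@H](C)O[Si](C)(C)C(C)(C)C
F7 | step 19 | C-16 carboxylic acid with free C-3 hydroxyl (seco acid of 28) | CC(=O)O[C@]1(C)CC[C@@H]([C@@H](C)C(=O)O)[C@H]2[C@@H]1[C@@H]1C/C(C)=C\CC[C@](C)(O)[C@H]2O1
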